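**Retrosynthetic overview**
1. The target comes from a fully protected precursor by one global Lewis-acid dealkylation; that precursor is cut at the C13–C14 bond of the side chain (alkyl–alkyl Negishi) into a tetralin-core bromide (31 heavy atoms) and a side-chain/caffeate zinc reagent (24 heavy atoms).
2. The zinc-reagent half is the Steglich ester of protected caffeic acid (catechol, then bromination, Heck, saponification) with (S)-3-bromo-2-methylpropanol (from (R)-Roche ester), followed by Br→I exchange.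
3. The core bromide comes from a tetralin alcohol by ortho-lithiation/carboxylation and Appel bromination; C1 is set by Ir-catalysed hydrogenation and C11 by Rh-catalysed conjugate addition of an alkenylboronate to ethyl crotonate.
4. The alkenylboronate comes from a 4-methyl-1-tetralone, made by Friedel–Crafts closure of an (R)-4-arylpentanoic acid; C4 is set by Ir-catalysed hydrogenation of the Wittig product of an aryl methyl ketone.
5. Rings: both benzene rings come from catechol; the only ring formed is the cyclohexane ring of the tetralin (Friedel–Crafts acylation, step 6).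

Assumption: where a chiral catalyst is named, the enantiomer given is the one expected by analogy with simple substrates to give the stated configuration; its antipode is used if the opposite sense is found.

**Step 1**
Reactants: 1 catechol
Product: 2 1,2-diisopropoxybenzene
Conditions: 2-bromopropane, K2CO3, DMF, 70 °C
Reagents that add atoms: 2-bromopropane, CC(C)Br
Why: Williamson ether synthesis; isopropyl aryl ethers survive acid, base and organolithiums and are cleaved by BCl3 at the end.

**Step 2**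
Reactants: 2 1,2-diisopropoxybenzene; 3 N-methoxy-N-methylacetamide
Product: 5 1-(2,3-diisopropoxyphenyl)ethan-1-one, via aryllithium 4 (not isolated)
Conditions: n-BuLi, TMEDA, Et2O, 0 °C to rt; then 3, −78 °C to rt; aq. work-up
Reagents that add atoms: none
Why: Directed ortho-metalation next to the alkoxy group, then Weinreb ketone synthesis (the chelated adduct prevents over-addition).

**Step 3**
Reactants: 6 3-bromopropanoic acid
Product: 7 (2-carboxyethyl)triphenylphosphonium bromide
Conditions: PPh3, MeCN, reflux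
Reagents that add atoms: triphenylphosphine, c1ccc(cc1)P(c1ccccc1)c1ccccc1
Why: SN2 quaternisation of PPh3 by the primary bromide gives the Wittig salt.

**Step 4**
Reactants: 5 1-(2,3-diisopropoxyphenyl)ethan-1-one; 7 (2-carboxyethyl)triphenylphosphonium bromide
Product: 9 (3E)-4-(2,3-diisopropoxyphenyl)pent-3-enoic acid, via phosphorus ylide 8 (not isolated)
Conditions: 7, NaHMDS (2 equiv per 7), THF, 0 °C; then 5, rt to 50 °C; HCl work-up; E isomer purified by crystallisation
Reagents that add atoms: none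
Why: Wittig olefination with the carboxylate-bearing ylide gives the β,γ-unsaturated acid, E-favoured (aryl trans to CH2CO2H).

**Step 5**
Reactants: 9 (3E)-4-(2,3-diisopropoxyphenyl)pent-3-enoic acid
Product: 10 (4R)-4-(2,3-diisopropoxyphenyl)pentanoic acid
Conditions: [Ir(cod)((Sa,S)-SIPHOX)]BArF (1 mol%), H2 (6 atm), Et3N (0.5 equiv), MeOH, rt
Reagents that add atoms: none
Why: Carboxyl-directed Ir/spiro-phosphine-oxazoline asymmetric hydrogenation of a β,γ-unsaturated acid; the catalyst selects the olefin face and sets the benzylic methyl centre (future C4) as R.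

**Step 6**
Reactants: 10 (4R)-4-(2,3-diisopropoxyphenyl)pentanoic acid
Product: 12 (4R)-5,6-diisopropoxy-4-methyl-3,4-dihydronaphthalen-1(2H)-one, via mixed anhydride 11 (not isolated)
Conditions: TFAA, CH2Cl2, 0 °C to rt
Reagents that add atoms: none
Why: Intramolecular Friedel–Crafts acylation at the only free ortho position, which is para to an isopropoxy group; the benzylic centre is not touched.

**Step 7**
Reactants: 12 (4R)-5,6-diisopropoxy-4-methyl-3,4-dihydronaphthalen-1(2H)-one
Product: 14 (4R)-5,6-diisopropoxy-4-methyl-3,4-dihydronaphthalen-1-yl trifluoromethanesulfonate, via potassium enolate 13 (not isolated)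
Conditions: KHMDS, THF, −78 °C; then PhNTf2, −78 °C to rt
Reagents that add atoms: N-phenylbis(trifluoromethanesulfonimide), O=S(=O)(N(c1ccccc1)S(=O)(=O)C(F)(F)F)C(F)(F)F
Why: Enol triflate formation; only C2 carries enolisable hydrogens, so the C1=C2 enolate is trapped.

**Step 8**
Reactants: 14 (4R)-5,6-diisopropoxy-4-methyl-3,4-dihydronaphthalen-1-yl trifluoromethanesulfonate
Product: 15 2-[(4R)-5,6-diisopropoxy-4-methyl-3,4-dihydronaphthalen-1-yl]-4,4,5,5-tetramethyl-1,3,2-dioxaborolane
Conditions: B2pin2, PdCl2(PPh3)2 (3 mol%), PPh3, KOPh, toluene, 50 °C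
Reagents that add atoms: bis(pinacolato)diboron, CC1(C)OB(OC1(C)C)B1OC(C)(C)C(C)(C)O1
Why: Miyaura borylation of an alkenyl triflate gives the alkenylboronate for the conjugate addition.

**Step 9**
Reactants: 15 the alkenylboronate from step 8; 16 ethyl (E)-but-2-enoate (3 equiv)
Product: 17 ethyl (3S)-3-[(4R)-5,6-diisopropoxy-4-methyl-3,4-dihydronaphthalen-1-yl]butanoate
Conditions: [Rh(cod)Cl]2 (3 mol%), (R)-BINAP (6.6 mol%), K3PO4, dioxane/H2O 10:1, 80 °C
Reagents that add atoms: none
Why: Hayashi–Miyaura Rh-catalysed asymmetric 1,4-addition; (R)-BINAP directs the alkenyl group to the 2-re face of the crotonate and sets C11 as S (the sense known for aryl additions to crotonates).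

**Step 10**
Reactants: 17 ethyl (3S)-3-[(4R)-5,6-diisopropoxy-4-methyl-3,4-dihydronaphthalen-1-yl]butanoate
Product: 18 ethyl (3S)-3-[(1S,4R)-5,6-diisopropoxy-4-methyl-1,2,3,4-tetrahydronaphthalen-1-yl]butanoate
Conditions: [Ir(cod)(L*)]BArF (L* = ThrePHOX-type phosphinite–oxazoline, 2 mol%), H2 (50 bar), CH2Cl2, rt
Reagents that add atoms: none
Why: Pfaltz-type Ir-catalysed asymmetric hydrogenation of a trisubstituted styrenic olefin; the catalyst enantiomer delivers H2 to the C1 face that carries the C11 methyl (anti to the CH2CO2Et arm), giving 1S with the side chain trans to the C4 methyl.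

**Step 11**
Reactants: 18 ethyl (3S)-3-[(1S,4R)-5,6-diisopropoxy-4-methyl-1,2,3,4-tetrahydronaphthalen-1-yl]butanoate
Product: 19 (3S)-3-[(1S,4R)-5,6-diisopropoxy-4-methyl-1,2,3,4-tetrahydronaphthalen-1-yl]butan-1-ol
Conditions: LiAlH4, THF, 0 °C; Fieser work-up
Reagents that add atoms: none
Why: Hydride reduction of the ester to the primary alcohol (C13); no stereocentre is affected.

**Step 12**
Reactants: 19 (3S)-3-[(1S,4R)-5,6-diisopropoxy-4-methyl-1,2,3,4-tetrahydronaphthalen-1-yl]butan-1-ol
Product: 21 tert-butyl (5R,8S)-8-[(2S)-4-hydroxybutan-2-yl]-3,4-diisopropoxy-5-methyl-5,6,7,8-tetrahydronaphthalene-2-carboxylate, via dilithio species 20 (not isolated)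
Conditions: s-BuLi (2.3 equiv), TMEDA, THF, −78 to −40 °C; then Boc2O (1.05 equiv), −78 °C; H2O quench at −78 °C
Reagents that add atoms: di-tert-butyl dicarbonate, CC(C)(C)OC(=O)OC(=O)OC(C)(C)C
Why: Directed ortho-metalation at the only ring C–H next to an alkoxy group; the aryllithium is acylated by Boc2O far faster than the lithium alkoxide at −78 °C, giving the tert-butyl ester directly.

**Step 13**
Reactants: 21 the hydroxy tert-butyl ester from step 12
Product: 22 tert-butyl (5R,8S)-8-[(2S)-4-bromobutan-2-yl]-3,4-diisopropoxy-5-methyl-5,6,7,8-tetrahydronaphthalene-2-carboxylate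
Conditions: CBr4, PPh3, CH2Cl2, 0 °C
Reagents that add atoms: tetrabromomethane, BrC(Br)(Br)Br
Why: Appel reaction turns the primary alcohol into the primary bromide under neutral conditions.

**Step 14**
Reactants: 2 1,2-diisopropoxybenzene
Product: 23 4-bromo-1,2-diisopropoxybenzene
Conditions: NBS, MeCN, 0 °C to rt
Reagents that add atoms: N-bromosuccinimide, O=C1CCC(=O)N1Br
Why: Electrophilic aromatic bromination para to an alkoxy group.

**Step 15**
Reactants: 23 4-bromo-1,2-diisopropoxybenzene; 24 methyl acrylate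
Product: 25 methyl (2E)-3-(3,4-diisopropoxyphenyl)prop-2-enoate
Conditions: Pd(OAc)2 (2 mol%), P(o-tol)3, Et3N, DMF, 100 °C
Reagents that add atoms: none
Why: Mizoroki–Heck reaction; syn-insertion/syn-β-hydride elimination gives the E-cinnamate.

**Step 16**
Reactants: 25 methyl (2E)-3-(3,4-diisopropoxyphenyl)prop-2-enoate
Product: 26 (2E)-3-(3,4-diisopropoxyphenyl)prop-2-enoic acid
Conditions: LiOH, THF/H2O, rt; then 1 M HCl
Reagents that add atoms: lithium hydroxide, [Li+].[OH-]
Why: Saponification of the methyl ester; the E double bond is unchanged.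

**Step 17**
Reactants: 27 methyl (2R)-3-hydroxy-2-methylpropanoate (Roche ester)
Product: 28 methyl (2S)-3-bromo-2-methylpropanoate
Conditions: CBr4, PPh3, CH2Cl2, 0 °C to rt
Reagents that add atoms: tetrabromomethane, BrC(Br)(Br)Br
Why: Appel reaction at the primary carbinol; the stereocentre is untouched (the descriptor changes only through CIP priorities).

**Step 18**
Reactants: 28 methyl (2S)-3-bromo-2-methylpropanoate
Product: 29 (2S)-3-bromo-2-methylpropan-1-ol
Conditions: DIBAL-H (2.2 equiv), CH2Cl2, −78 to 0 °C; Rochelle salt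
Reagents that add atoms: none
Why: DIBAL reduction of the ester to the alcohol without touching the C–Br bond.

**Step 19**
Reactants: 26 (2E)-3-(3,4-diisopropoxyphenyl)prop-2-enoic acid; 29 (2S)-3-bromo-2-methylpropan-1-ol
Product: 30 (2S)-3-bromo-2-methylpropyl (2E)-3-(3,4-diisopropoxyphenyl)prop-2-enoate
Conditions: DCC, DMAP (cat.), CH2Cl2, 0 °C to rt
Reagents that add atoms: none
Why: Steglich esterification of the primary alcohol; this places the caffeate on the future C16 oxygen.

**Step 20**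
Reactants: 30 the bromo ester from step 19
Product: 31 (2S)-3-iodo-2-methylpropyl (2E)-3-(3,4-diisopropoxyphenyl)prop-2-enoate
Conditions: NaI, acetone, reflux
Reagents that add atoms: sodium iodide, [Na+].[I-]
Why: Finkelstein exchange; the iodide allows zinc insertion at low temperature in the presence of the cinnamate.

**Step 21**
Reactants: 22 the core bromide from step 13; 31 the side-chain iodide from step 20
Product: 33 tert-butyl (5R,8S)-8-[(2S,6R)-7-{[(2E)-3-(3,4-diisopropoxyphenyl)prop-2-enoyl]oxy}-6-methylheptan-2-yl]-3,4-diisopropoxy-5-methyl-5,6,7,8-tetrahydronaphthalene-2-carboxylate, via alkylzinc iodide 32 (not isolated)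
Conditions: 31, Zn dust, LiCl, THF, 40 °C; then 22, Pd-PEPPSI-IPr (4 mol%), LiBr, THF/NMP 2:1, rt to 40 °C
Reagents that add atoms: none
Why: Alkyl–alkyl Negishi coupling (Pd–NHC) joins the two halves at C13–C14; the organozinc tolerates both esters and the enoate, and no stereocentre sits on a reacting carbon.

**Step 22**
Reactants: 33 the protected precursor from step 21
Product: 34 (5R,8S)-8-[(2S,6R)-7-{[(2E)-3-(3,4-dihydroxyphenyl)prop-2-enoyl]oxy}-6-methylheptan-2-yl]-3,4-dihydroxy-5-methyl-5,6,7,8-tetrahydronaphthalene-2-carboxylic acid (CNP0492979.1)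
Conditions: BCl3 (1 M in CH2Cl2, excess), CH2Cl2, −78 to 0 °C; then MeOH/H2O
Reagents that add atoms: none
Why: Lewis-acid dealkylation removes the four aryl isopropyl ethers and the tert-butyl ester by alkyl–oxygen cleavage, while the primary alkyl caffeate and the E-olefin survive at 0 °C or below.

**Compound list**
1 | catechol (benzene-1,2-diol) | Oc1ccccc1O | starting material
2 | 1,2-diisopropoxybenzene | CC(C)Oc1ccccc1OC(C)C | intermediate
3 | N-methoxy-N-methylacetamide | CC(=O)N(C)OC | starting material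
4 | (2,3-diisopropoxyphenyl)lithium | [Li]c1cccc(OC(C)C)c1OC(C)C | intermediate
5 | 1-(2,3-diisopropoxyphenyl)ethan-1-one | CC(=O)c1cccc(OC(C)C)c1OC(C)C | intermediate
6 | 3-bromopropanoic acid | OC(=O)CCBr | starting material
7 | (2-carboxyethyl)triphenylphosphonium bromide | OC(=O)CC[P+](c1ccccc1)(c1ccccc1)c1ccccc1.[Br-] | intermediate
8 | sodium 3-(triphenylphosphoranylidene)propanoate | [Na+].[O-]C(=O)CC=P(c1ccccc1)(c1ccccc1)c1ccccc1 | intermediate
9 | (3E)-4-(2,3-diisopropoxyphenyl)pent-3-enoic acid | OC(=O)C/C=C(\C)c1cccc(OC(C)C)c1OC(C)C | intermediate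
10 | (4R)-4-(2,3-diisopropoxyphenyl)pentanoic acid | OC(=O)CC[C@@H](C)c1cccc(OC(C)C)c1OC(C)C | intermediate
11 | (4R)-4-(2,3-diisopropoxyphenyl)pentanoic trifluoroacetic anhydride | O=C(CC[C@@H](C)c1cccc(OC(C)C)c1OC(C)C)OC(=O)C(F)(F)F | intermediate
12 | (4R)-5,6-diisopropoxy-4-methyl-3,4-dihydronaphthalen-1(2H)-one | O=C1CC[C@@H](C)c2c1ccc(OC(C)C)c2OC(C)C | intermediate
13 | potassium (4R)-5,6-diisopropoxy-4-methyl-3,4-dihydronaphthalen-1-olate | [K+].[O-]C1=CC[C@@H](C)c2c1ccc(OC(C)C)c2OC(C)C | intermediate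
14 | (4R)-5,6-diisopropoxy-4-methyl-3,4-dihydronaphthalen-1-yl trifluoromethanesulfonate | O=S(=O)(OC1=CC[C@@H](C)c2c1ccc(OC(C)C)c2OC(C)C)C(F)(F)F | intermediate
15 | 2-[(4R)-5,6-diisopropoxy-4-methyl-3,4-dihydronaphthalen-1-yl]-4,4,5,5-tetramethyl-1,3,2-dioxaborolane | CC1(C)OB(OC1(C)C)C1=CC[C@@H](C)c2c1ccc(OC(C)C)c2OC(C)C | intermediate
16 | ethyl (E)-but-2-enoate | CCOC(=O)/C=C/C | starting material
17 | ethyl (3S)-3-[(4R)-5,6-diisopropoxy-4-methyl-3,4-dihydronaphthalen-1-yl]butanoate | CCOC(=O)C[C@H](C)C1=CC[C@@H](C)c2c1ccc(OC(C)C)c2OC(C)C | intermediate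
18 | ethyl (3S)-3-[(1S,4R)-5,6-diisopropoxy-4-methyl-1,2,3,4-tetrahydronaphthalen-1-yl]butanoate | CCOC(=O)C[C@H](C)[C@@H]1CC[C@@H](C)c2c1ccc(OC(C)C)c2OC(C)C | intermediate
19 | (3S)-3-[(1S,4R)-5,6-diisopropoxy-4-methyl-1,2,3,4-tetrahydronaphthalen-1-yl]butan-1-ol | OCC[C@H](C)[C@@H]1CC[C@@H](C)c2c1ccc(OC(C)C)c2OC(C)C | intermediate
20 | lithium (3S)-3-[(1S,4R)-5,6-diisopropoxy-7-lithio-4-methyl-1,2,3,4-tetrahydronaphthalen-1-yl]butan-1-olate | [Li]OCC[C@H](C)[C@@H]1CC[C@@H](C)c2c1cc([Li])c(OC(C)C)c2OC(C)C | intermediate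
21 | tert-butyl (5R,8S)-8-[(2S)-4-hydroxybutan-2-yl]-3,4-diisopropoxy-5-methyl-5,6,7,8-tetrahydronaphthalene-2-carboxylate | OCC[C@H](C)[C@@H]1CC[C@@H](C)c2c1cc(C(=O)OC(C)(C)C)c(OC(C)C)c2OC(C)C | intermediate
22 | tert-butyl (5R,8S)-8-[(2S)-4-bromobutan-2-yl]-3,4-diisopropoxy-5-methyl-5,6,7,8-tetrahydronaphthalene-2-carboxylate | BrCC[C@H](C)[C@@H]1CC[C@@H](C)c2c1cc(C(=O)OC(C)(C)C)c(OC(C)C)c2OC(C)C | intermediate
23 | 4-bromo-1,2-diisopropoxybenzene | CC(C)Oc1ccc(Br)cc1OC(C)C | intermediate
24 | methyl acrylate | C=CC(=O)OC | starting material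
25 | methyl (2E)-3-(3,4-diisopropoxyphenyl)prop-2-enoate | COC(=O)/C=C/c1ccc(OC(C)C)c(OC(C)C)c1 | intermediate
26 | (2E)-3-(3,4-diisopropoxyphenyl)prop-2-enoic acid | OC(=O)/C=C/c1ccc(OC(C)C)c(OC(C)C)c1 | intermediate
27 | methyl (2R)-3-hydroxy-2-methylpropanoate | C[C@H](CO)C(=O)OC | starting material
28 | methyl (2S)-3-bromo-2-methylpropanoate | C[C@H](CBr)C(=O)OC | intermediate
29 | (2S)-3-bromo-2-methylpropan-1-ol | C[C@H](CBr)CO | intermediate
30 | (2S)-3-bromo-2-methylpropyl (2E)-3-(3,4-diisopropoxyphenyl)prop-2-enoate | C[C@H](CBr)COC(=O)/C=C/c1ccc(OC(C)C)c(OC(C)C)c1 | intermediate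
31 | (2S)-3-iodo-2-methylpropyl (2E)-3-(3,4-diisopropoxyphenyl)prop-2-enoate | C[C@H](CI)COC(=O)/C=C/c1ccc(OC(C)C)c(OC(C)C)c1 | intermediate
32 | [(2S)-3-{[(2E)-3-(3,4-diisopropoxyphenyl)prop-2-enoyl]oxy}-2-methylpropyl]zinc iodide | C[C@H](C[Zn]I)COC(=O)/C=C/c1ccc(OC(C)C)c(OC(C)C)c1 | intermediate
33 | tert-butyl (5R,8S)-8-[(2S,6R)-7-{[(2E)-3-(3,4-diisopropoxyphenyl)prop-2-enoyl]oxy}-6-methylheptan-2-yl]-3,4-diisopropoxy-5-methyl-5,6,7,8-tetrahydronaphthalene-2-carboxylate | C[C@H](CCC[C@H](C)[C@@H]1CC[C@@H](C)c2c1cc(C(=O)OC(C)(C)C)c(OC(C)C)c2OC(C)C)COC(=O)/C=C/c1ccc(OC(C)C)c(OC(C)C)c1 | intermediate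
34 | (5R,8S)-8-[(2S,6R)-7-{[(2E)-3-(3,4-dihydroxyphenyl)prop-2-enoyl]oxy}-6-methylheptan-2-yl]-3,4-dihydroxy-5-methyl-5,6,7,8-tetrahydronaphthalene-2-carboxylic acid (CNP0492979.1) | C[C@H](CCC[C@H](C)[C@@H]1CC[C@@H](C)c2c1cc(C(=O)O)c(O)c2O)COC(=O)/C=C/c1ccc(O)c(O)c1 | target

**Totals**
Total step count: 22. Longest linear sequence: 14 steps (1, 2, 4–13, 21, 22), which is 0.64 of the total.

**The three steps most likely to fail, with fallbacks**

Step 21 (alkyl–alkyl Negishi with a β-branched zinc reagent next to a cinnamate). The fallback sets out from bromide 22 and bromo alcohol 29 and comes back at 33. Alcohol 29 is silylated (TBSCl, imidazole, DMF) to tert-butyl[(2S)-3-bromo-2-methylpropoxy]dimethylsilane F3. F3 is converted with Mg in THF into the Grignard reagent [(2S)-3-{[tert-butyl(dimethyl)silyl]oxy}-2-methylpropyl]magnesium bromide F4. F4 is coupled with 22 under copper catalysis (Li2CuCl4, THF, −20 to 0 °C; the hindered tert-butyl benzoate tolerates this) to give the silyl ether tert-butyl (5R,8S)-8-[(2S,6R)-7-{[tert-butyl(dimethyl)silyl]oxy}-6-methylheptan-2-yl]-3,4-diisopropoxy-5-methyl-5,6,7,8-tetrahydronaphthalene-2-carboxylate F5. TBAF then frees the primary alcohol tert-butyl (5R,8S)-8-[(2S,6R)-7-hydroxy-6-methylheptan-2-yl]-3,4-diisopropoxy-5-methyl-5,6,7,8-tetrahydronaphthalene-2-carboxylate F6, which is esterified with acid 26 (DCC, DMAP) to give 33. The carbon–carbon bond is thus made with a robust Grignard/copper coupling before the enoate is present, at the cost of a more linear endgame.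

Step 10 (facial selectivity of the C1=C2 hydrogenation; the pseudo-axial C4 methyl shields the face that must be hydrogenated). The fallback sets out from ester 17 and comes back at 19. Ester 17 is reduced with LiAlH4 to the unsaturated alcohol (3S)-3-[(4R)-5,6-diisopropoxy-4-methyl-3,4-dihydronaphthalen-1-yl]butan-1-ol F2. The styrenic double bond of F2 is then reduced with Li in NH3/THF/t-BuOH at −78 °C. Protonation of the benzylic anion is under thermodynamic control and should favour the isomer with both the C1 and C4 substituents pseudo-axial, that is the trans compound 19. A hydroxyl-directed (Crabtree) hydrogenation of F2 is not used, because it would deliver hydrogen from the face of the C12 arm and give the C1 epimer.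

Step 9 (Rh-catalysed addition of a hindered alkenylboronate to a simple enoate). The fallback sets out from triflate 14 and comes back at 17. Heck coupling of 14 with ethyl acrylate (Pd(OAc)2, PPh3, Et3N, DMF, 70 °C) gives the dienoate ethyl (2E)-3-[(4R)-5,6-diisopropoxy-4-methyl-3,4-dihydronaphthalen-1-yl]prop-2-enoate F1. Copper-catalysed asymmetric 1,4-addition of MeMgBr to F1 (CuI, Tol-BINAP, t-BuOMe, −20 °C; ligand enantiomer chosen for 3S) then gives 17 directly. The roles are reversed here: the methyl group is the nucleophile and the ring-bearing enoate the acceptor; the ring-substituted δ-carbon disfavours 1,6-addition.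

**Further compounds**
F1 | step 9 | ethyl (2E)-3-[(4R)-5,6-diisopropoxy-4-methyl-3,4-dihydronaphthalen-1-yl]prop-2-enoate | CCOC(=O)/C=C/C1=CC[C@@H](C)c2c1ccc(OC(C)C)c2OC(C)C
F2 | step 10 | (3S)-3-[(4R)-5,6-diisopropoxy-4-methyl-3,4-dihydronaphthalen-1-yl]butan-1-ol | OCC[C@H](C)C1=CC[C@@H](C)c2c1ccc(OC(C)C)c2OC(C)C
F3 | step 21 | tert-butyl[(2S)-3-bromo-2-methylpropoxy]dimethylsilane | C[C@H](CBr)CO[Si](C)(C)C(C)(C)C
F4 | step 21 | [(2S)-3-{[tert-butyl(dimethyl)silyl]oxy}-2-methylpropyl]magnesium bromide | C[C@H](C[Mg]Br)CO[Si](C)(C)C(C)(C)C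
F5 | step 21 | tert-butyl (5R,8S)-8-[(2S,6R)-7-{[tert-butyl(dimethyl)silyl]oxy}-6-methylheptan-2-yl]-3,4-diisopropoxy-5-methyl-5,6,7,8-tetrahydronaphthalene-2-carboxylate | C[C@H](CCC[C@H](C)[C@@H]1CC[C@@H](C)c2c1cc(C(=O)OC(C)(C)C)c(OC(C)C)c2OC(C)C)CO[Si](C)(C)C(C)(C)C
F6 | step 21 | tert-butyl (5R,8S)-8-[(2S,6R)-7-hydroxy-6-methylheptan-2-yl]-3,4-diisopropoxy-5-methyl-5,6,7,8-tetrahydronaphthalene-2-carboxylate | C[C@H](CCC[C@H](C)[C@@H]1CC[C@@H](C)c2c1cc(C(=O)OC(C)(C)C)c(OC(C)C)c2OC(C)C)CO
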